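**Retrosynthetic overview**

1. Late disconnections: the C3–O ester (3,4-dimethoxybenzoyl chloride), two aryl methyl ethers, and the pyranone ring of the chromone (Claisen condensation and cyclodehydration of an o-hydroxyacetophenone made by Friedel–Crafts acetylation). These lead back to (3S,4R)-1-methyl-4-(2,4,6-trimethoxyphenyl)piperidin-3-ol.
2. Key disconnection: the piperidine C4–C5 bond, closed by an aldol condensation inside a hydrogen-borrowing cycle on a chiral ruthenium catalyst. A racemic open-chain amino diol loses only water, and both stereocentres are set by dynamic kinetic resolution.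
3. Enabling feature: in the piperidine, carbinol C3 lies between benzylic C4 and C2–N1, and N1–C6–C5 is a 2-aminoethyl unit. At the ketone level C4–H (alpha to C3=O and benzylic to the trioxygenated benzene ring that becomes ring A) is the only enolisable position that can reach C5 through a six-membered ring, and it is configurationally labile.
4. The amino diol comes from 1,3,5-trimethoxybenzene, epichlorohydrin and 2-(methylamino)ethanol.
5. Ring order: ring A is bought; the piperidine is closed in step 3; the pyranone ring is closed in step 5.

Key step: step 3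

Assumption: the facial sense of hydride delivery by RuCl2[(S)-binap][(R,R)-dpen] is taken by analogy with 2-substituted cyclohexanones; if it were opposite, the mirror-image catalyst would be used (binap = 2,2'-bis(diphenylphosphino)-1,1'-binaphthyl, dpen = 1,2-diphenylethane-1,2-diamine).

**Route**

Step 1
Reactants: 1 1,3,5-trimethoxybenzene; 2 (±)-epichlorohydrin
Product: 4 (±)-1-chloro-3-(2,4,6-trimethoxyphenyl)propan-2-ol, via 2,4,6-trimethoxyphenyllithium 3 (not isolated)
Conditions: n-BuLi, TMEDA, THF, 0 °C to rt; then 2, BF3·OEt2, −78 °C; aq NH4Cl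
Reagents that add atoms: none
Why: Lithiation between two methoxy groups (directed ortho-metalation) gives the aryllithium, which should open the BF3-activated epoxide at its CH2 terminus (Lewis-acid-promoted organolithium epoxide opening); direct displacement of chloride would give epoxide 6 and hence the same amino diol, and the carbinol centre is formed racemic because step 3 erases it.

Step 2
Reactants: 4 (±)-1-chloro-3-(2,4,6-trimethoxyphenyl)propan-2-ol; 5 2-(methylamino)ethanol
Product: 7 (±)-1-[(2-hydroxyethyl)(methyl)amino]-3-(2,4,6-trimethoxyphenyl)propan-2-ol, via benzyl oxirane 6 (not isolated)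
Conditions: 5 (3 equiv), K2CO3, EtOH, 70 °C
Reagents that add atoms: none
Why: Carbonate closes the chlorohydrin to the terminal epoxide and the secondary amine opens it at the CH2 terminus (epoxide aminolysis, SN2), so the 1,2-amino alcohol should form regioselectively; no stereocontrol is needed.

Step 3
Reactants: 7 (±)-1-[(2-hydroxyethyl)(methyl)amino]-3-(2,4,6-trimethoxyphenyl)propan-2-ol
Product: 11 (3S,4R)-1-methyl-4-(2,4,6-trimethoxyphenyl)piperidin-3-ol, via keto aldehyde 8 (not isolated), via enone 9 (not isolated), via racemic ketone 10 (not isolated)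
Conditions: trans-RuCl2[(S)-binap][(R,R)-dpen] (3 mol %), KOtBu (0.5 equiv), toluene/t-AmOH, 70 °C, sealed under argon; then H2 (10 bar), 30 °C
Reagents that add atoms: none
Why: Proposed new method: the Ru–H/amido catalyst reversibly dehydrogenates both carbinols of 7 to keto aldehyde 8, whose only enolate able to reach the aldehyde through a six-membered ring is the benzylic C4 enolate, so base-mediated aldol condensation (6-(enolexo)-exo-trig) forms C4–C5 and gives enone 9; the stored hydrogen is then returned to C4=C5 (directly or through the allylic alcohol and its redox isomerisation) and to the C3 carbonyl, so that 7 loses only water. The closest known reaction types are the enantioselective Guerbet reaction (hydrogen-borrowing beta-alkylation of secondary alcohols by primary alcohols on ruthenium diphosphine–diamine catalysts), hydrogen-borrowing annulations of diols that close six-membered rings, and the Noyori dynamic kinetic resolution of 2-substituted cyclohexanones to cis-2-substituted cyclohexanols. Ketone 10 should racemise quickly at C4, which is alpha to the carbonyl and benzylic to the trimethoxyphenyl ring, so the chiral catalyst can funnel both C3 epimers of 7 and both enantiomers of 10 into one product. C3 is set by catalyst-controlled outer-sphere hydride delivery to one carbonyl face; C4 follows because the catalyst should reduce fastest the enantiomer of 10 that carries the aryl group equatorial, with hydride arriving from the equatorial direction, which gives the axial hydroxyl cis to the aryl group. The step needs the aldol ring closure to outrun lactonisation of the hydroxy aldehyde and intermolecular condensation, which the six-membered intramolecular geometry and the acidity of C4–H favour, and it needs the product not to be re-oxidised, which the closing hydrogen atmosphere at low temperature should secure.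

Step 4
Reactants: 11 (3S,4R)-1-methyl-4-(2,4,6-trimethoxyphenyl)piperidin-3-ol
Product: 12 (3S,4R)-4-(3-acetyl-2-hydroxy-4,6-dimethoxyphenyl)-1-methylpiperidin-3-yl acetate
Conditions: Ac2O, BF3·OEt2, CH2Cl2, 0 °C to rt; aq Na2CO3
Reagents that add atoms: acetic anhydride CC(=O)OC(C)=O
Why: Friedel–Crafts acetylation should occur at one of the two equivalent free positions of the trioxygenated ring while the alcohol is O-acetylated, and the boron-chelated aryl ketone then loses the ortho methyl ether squeezed between the acetyl and piperidinyl groups (chelation-assisted demethylation, closely precedented on 4-(2,4,6-trimethoxyphenyl)piperidines); no stereocentre is touched.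

Step 5
Reactants: 12 (3S,4R)-4-(3-acetyl-2-hydroxy-4,6-dimethoxyphenyl)-1-methylpiperidin-3-yl acetate
Product: 14 8-[(3S,4R)-3-hydroxy-1-methylpiperidin-4-yl]-5,7-dimethoxy-2-methyl-4H-chromen-4-one, via 1,3-diketone 13 (not isolated)
Conditions: NaH, EtOAc, reflux; then conc. HCl, MeOH, 60 °C; aq NaHCO3
Reagents that add atoms: ethyl acetate CCOC(C)=O
Why: Claisen condensation of the methyl ketone enolate with ethyl acetate gives the 1,3-diketone, and acid should then close the pyranone ring by 6-exo-trig attack of the only free phenol on the distal carbonyl followed by dehydration (chromone synthesis by cyclodehydration), with acid methanolysis of the O-acetate in the same pot; because the other ortho oxygen is still methylated, only the 8-substituted chromone can form.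

Step 6
Reactants: 14 8-[(3S,4R)-3-hydroxy-1-methylpiperidin-4-yl]-5,7-dimethoxy-2-methyl-4H-chromen-4-one
Product: 15 rohitukine [5,7-dihydroxy-8-[(3S,4R)-3-hydroxy-1-methylpiperidin-4-yl]-2-methyl-4H-chromen-4-one]
Conditions: pyridine hydrochloride (excess), 180 °C; aq NaHCO3 to pH 8
Reagents that add atoms: none
Why: The pyridinium chloride melt should cleave both aryl methyl ethers by chloride SN2 attack on the protonated ethers (aryl methyl ether cleavage, closely precedented on 5,7-dimethoxychromones carrying this piperidinol), leaving the protonated amino alcohol and its stereocentres unchanged.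

Step 7
Reactants: 15 rohitukine; 16 3,4-dimethoxybenzoyl chloride
Product: 18 chrotacumine D [(3S,4R)-4-(5,7-dihydroxy-2-methyl-4-oxo-4H-chromen-8-yl)-1-methylpiperidin-3-yl 3,4-dimethoxybenzoate], via bis-ester 17 (not isolated)
Conditions: 16 (3 equiv), pyridine, DMAP (0.2 equiv), CH2Cl2, 0 °C to rt; then NH3 (7 M in MeOH), 0 °C
Reagents that add atoms: none
Why: DMAP-catalysed acylation should esterify the secondary alcohol and also the acidic 7-phenol, and ammonolysis at 0 °C then removes only the aryl ester (phenoxide leaving group; chemoselective deacylation of phenolic esters), as it would any 5-O-ester, while the hindered alkyl benzoate stays; C3 keeps its configuration because only its O–H bond is changed.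

**Compound list**

1 | 1,3,5-trimethoxybenzene | COc1cc(OC)cc(OC)c1 | starting material
2 | (±)-epichlorohydrin [2-(chloromethyl)oxirane] | ClCC1CO1 | starting material
3 | 2,4,6-trimethoxyphenyllithium | [Li]c1c(OC)cc(OC)cc1OC | intermediate
4 | (±)-1-chloro-3-(2,4,6-trimethoxyphenyl)propan-2-ol | COc1cc(OC)c(CC(O)CCl)c(OC)c1 | intermediate
5 | 2-(methylamino)ethanol | CNCCO | starting material
6 | (±)-2-(2,4,6-trimethoxybenzyl)oxirane | COc1cc(OC)c(CC2CO2)c(OC)c1 | intermediate
7 | (±)-1-[(2-hydroxyethyl)(methyl)amino]-3-(2,4,6-trimethoxyphenyl)propan-2-ol | COc1cc(OC)c(CC(O)CN(C)CCO)c(OC)c1 | intermediate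
8 | 2-{methyl[2-oxo-3-(2,4,6-trimethoxyphenyl)propyl]amino}acetaldehyde (keto aldehyde) | COc1cc(OC)c(CC(=O)CN(C)CC=O)c(OC)c1 | intermediate
9 | 1-methyl-4-(2,4,6-trimethoxyphenyl)-1,6-dihydropyridin-3(2H)-one (enone) | COc1cc(OC)c(C2=CCN(C)CC2=O)c(OC)c1 | intermediate
10 | (±)-1-methyl-4-(2,4,6-trimethoxyphenyl)piperidin-3-one | COc1cc(OC)c(C2CCN(C)CC2=O)c(OC)c1 | intermediate
11 | (3S,4R)-1-methyl-4-(2,4,6-trimethoxyphenyl)piperidin-3-ol | O[C@@H]1CN(C)CC[C@@H]1c1c(OC)cc(OC)cc1OC | intermediate
12 | (3S,4R)-4-(3-acetyl-2-hydroxy-4,6-dimethoxyphenyl)-1-methylpiperidin-3-yl acetate | CC(=O)O[C@@H]1CN(C)CC[C@@H]1c1c(O)c(C(C)=O)c(OC)cc1OC | intermediate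
13 | (3S,4R)-4-[2-hydroxy-4,6-dimethoxy-3-(3-oxobutanoyl)phenyl]-1-methylpiperidin-3-yl acetate (1,3-diketone) | CC(=O)O[C@@H]1CN(C)CC[C@@H]1c1c(O)c(C(=O)CC(C)=O)c(OC)cc1OC | intermediate
14 | 8-[(3S,4R)-3-hydroxy-1-methylpiperidin-4-yl]-5,7-dimethoxy-2-methyl-4H-chromen-4-one | O[C@@H]1CN(C)CC[C@@H]1c1c(OC)cc(OC)c2c(=O)cc(C)oc12 | intermediate
15 | rohitukine, 5,7-dihydroxy-8-[(3S,4R)-3-hydroxy-1-methylpiperidin-4-yl]-2-methyl-4H-chromen-4-one | O[C@@H]1CN(C)CC[C@@H]1c1c(O)cc(O)c2c(=O)cc(C)oc12 | intermediate
16 | 3,4-dimethoxybenzoyl chloride | COc1ccc(C(Cl)=O)cc1OC | starting material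
17 | (3S,4R)-4-[7-(3,4-dimethoxybenzoyloxy)-5-hydroxy-2-methyl-4-oxo-4H-chromen-8-yl]-1-methylpiperidin-3-yl 3,4-dimethoxybenzoate (bis-ester) | COc1ccc(C(=O)O[C@@H]2CN(C)CC[C@@H]2c2c(OC(=O)c3ccc(OC)c(OC)c3)cc(O)c3c(=O)cc(C)oc23)cc1OC | intermediate
18 | chrotacumine D, (3S,4R)-4-(5,7-dihydroxy-2-methyl-4-oxo-4H-chromen-8-yl)-1-methylpiperidin-3-yl 3,4-dimethoxybenzoate | COc1ccc(C(=O)O[C@@H]2CN(C)CC[C@@H]2c2c(O)cc(O)c3c(=O)cc(C)oc23)cc1OC | target

**Step count**

Total steps: 7. Longest linear sequence: 7 steps (from 1).

**Steps most likely to fail, with fallbacks**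

Step 3 (Proposed new method). The cascade may be diverted by oxidative lactonisation of the cyclic hemiacetal of the hydroxy aldehyde to a morpholin-2-one with loss of hydrogen, by intermolecular aldol condensation, or by incomplete return of hydrogen to C4=C5. Enantiomeric purity may also erode through reversible dehydrogenation of the product. The fallback closes the same bond by known, stepwise chemistry and sets out from 4. Dess–Martin oxidation would give 1-chloro-3-(2,4,6-trimethoxyphenyl)propan-2-one F1. SN2 amination with 2,2-dimethoxy-N-methylethanamine (K2CO3, MeCN) would give 1-[(2,2-dimethoxyethyl)(methyl)amino]-3-(2,4,6-trimethoxyphenyl)propan-2-one F2. Aqueous HCl at 60 °C would unmask the aldehyde and drive the intramolecular aldol condensation to enone 9, now isolated. Hydrogenation over Pd/C would give racemic ketone 10. A separate Noyori–Ikariya transfer hydrogenation with dynamic kinetic resolution, RuCl(p-cymene)[TsDPEN] (the enantiomer that gives the 3S,4R product) in HCO2H/Et3N, would reduce 10 to the cis alcohol, and the route is rejoined at 11.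

Step 7. Acylation of the hindered axial carbinol next to the ortho-disubstituted aryl group may stall, or the alkyl ester may be partly lost while the aryl ester is cleaved. The fallback sets out from 15 and masks the phenol before esterification. TBSCl and imidazole in DMF should silylate the acidic 7-phenol selectively to give 7-O-(tert-butyldimethylsilyl)rohitukine F3. Steglich esterification with 3,4-dimethoxybenzoic acid (EDC·HCl, DMAP, CH2Cl2) would give the silyl ether ester F4. HF·pyridine in THF would then remove the silyl group, and the route is rejoined at 18.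

Step 1. The hindered aryllithium may be consumed as an aryl borate, or attack on the bifunctional electrophile may be slow and unselective. The fallback brings in the three-carbon unit as an allyl group and sets out from 1. Lithiation as before to 3 and alkylation with allyl bromide would give 2-allyl-1,3,5-trimethoxybenzene F5. Epoxidation with mCPBA and NaHCO3 in CH2Cl2 would give epoxide 6, now isolated, which 5 opens under the conditions of step 2, and the route is rejoined at 7.

**Further compounds**

F1 | step 3 | 1-chloro-3-(2,4,6-trimethoxyphenyl)propan-2-one | COc1cc(OC)c(CC(=O)CCl)c(OC)c1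
F2 | step 3 | 1-[(2,2-dimethoxyethyl)(methyl)amino]-3-(2,4,6-trimethoxyphenyl)propan-2-one | COc1cc(OC)c(CC(=O)CN(C)CC(OC)OC)c(OC)c1
F3 | step 7 | 7-[(tert-butyldimethylsilyl)oxy]-5-hydroxy-8-[(3S,4R)-3-hydroxy-1-methylpiperidin-4-yl]-2-methyl-4H-chromen-4-one | O[C@@H]1CN(C)CC[C@@H]1c1c(O[Si](C)(C)C(C)(C)C)cc(O)c2c(=O)cc(C)oc12
F4 | step 7 | (3S,4R)-4-{7-[(tert-butyldimethylsilyl)oxy]-5-hydroxy-2-methyl-4-oxo-4H-chromen-8-yl}-1-methylpiperidin-3-yl 3,4-dimethoxybenzoate | COc1ccc(C(=O)O[C@@H]2CN(C)CC[C@@H]2c2c(O[Si](C)(C)C(C)(C)C)cc(O)c3c(=O)cc(C)oc23)cc1OC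
F5 | step 1 | 2-allyl-1,3,5-trimethoxybenzene | C=CCc1c(OC)cc(OC)cc1OC
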